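The central ring C is made last, from a 2-pyrone that already carries both outer diaryl ether halves. Ring C is a 2,5-bis(aryloxy)resorcinol: its C1 (oxygen to ring B), the hydroxylated C2 and C6, and C4 (oxygen to ring D) correspond to the exocyclic CH2, the lactone carbonyl, C6 and C4 of a 4-aryloxy-6-(aryloxymethyl)-2-pyrone. In one operation an alkoxide opens the lactone and the resulting keto ester recloses by Claisen condensation, forming the C1–C2 bond and ring C as a free resorcinol, with no hindered diaryl ether coupling. The precursor is that pyrone with the DE aryloxy group on C4, the AB aryloxymethyl group on C6, and nine methyl ethers.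

Key step: step 11

Remark: rings are lettered A to E from the 3,5-dihydroxyphenoxy end to the 2,4,6-trihydroxyphenoxy end; the target is achiral, so no stereocentre has to be set; all starting materials are assumed to be catalogue compounds.

Step 1
Reactants: 1 triacetic acid lactone (4-hydroxy-6-methyl-2H-pyran-2-one)
Product: 2 4-bromo-6-methyl-2H-pyran-2-one
Conditions: Bu4NBr, P2O5, toluene, 100 °C
Reagents that add atoms: tetrabutylammonium bromide, CCCC[N+](CCCC)(CCCC)CCCC.[Br-]
Why: Deoxybromination of a vinylogous acid, in which P2O5 turns the C4 hydroxyl into a phosphate leaving group that bromide replaces by addition–elimination, a standard way to 4-bromo-2-pyrones.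

Step 2
Reactants: 2 4-bromo-6-methyl-2H-pyran-2-one
Product: 3 4-bromo-6-(bromomethyl)-2H-pyran-2-one
Conditions: NBS (1.05 equiv), AIBN (cat.), PhCF3, 85 °C
Reagents that add atoms: N-bromosuccinimide, O=C1CCC(=O)N1Br
Why: Wohl–Ziegler radical bromination of the C6 methyl group, as practised on 4-methoxy-6-methyl-2-pyrone; the electron-poor ring resists ionic bromination and no electron-rich arene is present yet.

Step 3
Reactants: 4 2-hydroxy-4,6-dimethoxybenzaldehyde (4,6-dimethoxysalicylaldehyde)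
Product: 5 2-(benzyloxy)-4,6-dimethoxybenzaldehyde
Conditions: BnBr, K2CO3, DMF, 60 °C
Reagents that add atoms: benzyl bromide, BrCc1ccccc1
Why: Williamson benzylation of the chelated phenol; the benzyl group masks the oxygen that later links ring B to the pyrone and is the only group in the route removed by hydrogenolysis.

Step 4
Reactants: 5 2-(benzyloxy)-4,6-dimethoxybenzaldehyde
Product: 7 2-(benzyloxy)-4,6-dimethoxyphenol, via aryl formate 6 (not isolated)
Conditions: mCPBA (1.1 equiv), CH2Cl2, 0 °C to rt; then K2CO3 (cat.), MeOH, argon, rt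
Reagents that add atoms: 3-chloroperoxybenzoic acid, OOC(=O)c1cccc(Cl)c1
Why: Baeyer–Villiger (Dakin-type) oxidation in which the electron-rich aryl group migrates to give the aryl formate, which mild methanolysis cleaves to the phenol that becomes the ether oxygen between rings A and B.

Step 5
Reactants: 7 2-(benzyloxy)-4,6-dimethoxyphenol; 8 1-iodo-3,5-dimethoxybenzene
Product: 9 1-(benzyloxy)-2-(3,5-dimethoxyphenoxy)-3,5-dimethoxybenzene
Conditions: CuI (10 mol%), picolinic acid (20 mol%), K3PO4, DMSO, 90 °C, argon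
Reagents that add atoms: none
Why: Copper-catalysed Ullmann diaryl ether synthesis; the picolinic acid system is suited to 2,6-disubstituted phenols and the aryl iodide partner is unhindered.

Step 6
Reactants: 9 1-(benzyloxy)-2-(3,5-dimethoxyphenoxy)-3,5-dimethoxybenzene
Product: 10 2-(3,5-dimethoxyphenoxy)-3,5-dimethoxyphenol (AB phenol)
Conditions: H2 (1 atm), 10% Pd/C, EtOAc–MeOH, rt
Reagents that add atoms: none
Why: Catalytic hydrogenolysis removes only the benzyl ether, while methyl and diaryl ethers are inert.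

Step 7
Reactants: 11 2,4,6-trimethoxyphenol; 12 2-bromo-4,6-dimethoxybenzaldehyde
Product: 13 2,4-dimethoxy-6-(2,4,6-trimethoxyphenoxy)benzaldehyde
Conditions: CuI (10 mol%), picolinic acid (20 mol%), K3PO4, DMSO, 90 °C, argon
Reagents that add atoms: none
Why: Copper-catalysed Ullmann etherification in which the hindered, electron-rich phenol is the nucleophile and the aryl bromide is activated by its ortho formyl group, a polarity that avoids a doubly ortho-substituted, electron-rich aryl halide.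

Step 8
Reactants: 13 2,4-dimethoxy-6-(2,4,6-trimethoxyphenoxy)benzaldehyde
Product: 15 2,4-dimethoxy-6-(2,4,6-trimethoxyphenoxy)phenol (DE phenol), via aryl formate 14 (not isolated)
Conditions: mCPBA (1.1 equiv), CH2Cl2, 0 °C; then K2CO3 (cat.), MeOH, argon, rt
Reagents that add atoms: 3-chloroperoxybenzoic acid, OOC(=O)c1cccc(Cl)c1
Why: Baeyer–Villiger (Dakin-type) oxidation with migration of the electron-rich ring D aryl group followed by methanolysis of the formate; limiting the peracid at 0 °C should spare the trimethoxyphenoxy ring.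

Step 9
Reactants: 3 4-bromo-6-(bromomethyl)-2H-pyran-2-one; 10 2-(3,5-dimethoxyphenoxy)-3,5-dimethoxyphenol
Product: 16 4-bromo-6-{[2-(3,5-dimethoxyphenoxy)-3,5-dimethoxyphenoxy]methyl}-2H-pyran-2-one
Conditions: K2CO3, acetone, 0 °C to rt; 10 added slowly to 3 (1.3 equiv)
Reagents that add atoms: none
Why: Williamson ether synthesis, in which SN2 displacement at the primary, pyrone-activated CH2Br should outpace addition–elimination at C4 at or below room temperature with a weak base, and slow addition of 10 to an excess of 3 reinforces this.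

Step 10
Reactants: 16 4-bromo-6-{[2-(3,5-dimethoxyphenoxy)-3,5-dimethoxyphenoxy]methyl}-2H-pyran-2-one; 15 2,4-dimethoxy-6-(2,4,6-trimethoxyphenoxy)phenol
Product: 17 4-[2,4-dimethoxy-6-(2,4,6-trimethoxyphenoxy)phenoxy]-6-{[2-(3,5-dimethoxyphenoxy)-3,5-dimethoxyphenoxy]methyl}-2H-pyran-2-one
Conditions: Cs2CO3, MeCN, 50 °C
Reagents that add atoms: none
Why: Addition–elimination (vinylogous acyl substitution) of bromide at C4 by the phenoxide, the known route from 4-bromo-2-pyrones to 4-aryloxy-2-pyrones; C4 is now the only electrophilic carbon that carries a leaving group.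

Step 11
Reactants: 17 4-[2,4-dimethoxy-6-(2,4,6-trimethoxyphenoxy)phenoxy]-6-{[2-(3,5-dimethoxyphenoxy)-3,5-dimethoxyphenoxy]methyl}-2H-pyran-2-one
Product: 19 2-[2-(3,5-dimethoxyphenoxy)-3,5-dimethoxyphenoxy]-5-[2,4-dimethoxy-6-(2,4,6-trimethoxyphenoxy)phenoxy]benzene-1,3-diol (nona-O-methyl pentamer; ring C resorcinol free), via ring-opened keto ester 18 (not isolated)
Conditions: Mg(OMe)2 (5 equiv), MeOH–THF, 65 °C, argon; then degassed 1 M HCl, 0 °C
Reagents that add atoms: none
Why: Methoxide from Mg(OMe)2 adds to the lactone carbonyl and the ring opens to the magnesium dienolate of keto ester 18, whose ester and aryloxyacetyl arm stay on the same side of the enol-ether double bond; proton transfer gives the enolate at the aryloxy-bearing terminal carbon, which attacks the methyl ester, and loss of methoxide plus two enolisations gives the resorcinolate. The closest known reaction is the alkoxide-induced isomerisation of 4-methoxy-6-methyl-2-pyrone to 5-methoxyresorcinol, applied here to a pyrone with aryloxy groups at C4 and on the C6 methyl carbon. Ring C closes by a 6-exo-trig Claisen (Dieckmann-type) condensation that forms its C1–C2 bond. No stereocentre is created. The step needs attack at the lactone carbonyl in preference to addition–elimination at C4, which would expel the ring D aryloxide: magnesium chelation activates the carbonyl and should hold the opened chain as an electron-rich dienolate that resists conjugate exchange, the two ortho substituents of ring D screen C4, and the aryloxy group acidifies the carbon that must become the nucleophile. Aromatisation should make the closure irreversible.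

Step 12
Reactants: 19 2-[2-(3,5-dimethoxyphenoxy)-3,5-dimethoxyphenoxy]-5-[2,4-dimethoxy-6-(2,4,6-trimethoxyphenoxy)phenoxy]benzene-1,3-diol
Product: 20 2-[2-(3,5-dihydroxyphenoxy)-3,5-dihydroxyphenoxy]-5-[2,4-dihydroxy-6-(2,4,6-trihydroxyphenoxy)phenoxy]benzene-1,3-diol (CNP0018313.0)
Conditions: BBr3 (20 equiv), CH2Cl2, −78 °C to rt, argon; then ice-water, EtOAc; Sephadex LH-20, degassed MeOH
Reagents that add atoms: none
Why: Lewis acid cleavage of the nine aryl methyl ethers by BBr3 (bromide attacks the O-methyl carbon of each boron-complexed ether); the diaryl ether links offer no alkyl carbon and should survive, and exclusion of air protects the polyphenol.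

Compound list
1 | triacetic acid lactone (4-hydroxy-6-methyl-2H-pyran-2-one) | Cc1cc(O)cc(=O)o1 | starting material
2 | 4-bromo-6-methyl-2H-pyran-2-one | Cc1cc(Br)cc(=O)o1 | intermediate
3 | 4-bromo-6-(bromomethyl)-2H-pyran-2-one | BrCc1cc(Br)cc(=O)o1 | intermediate
4 | 2-hydroxy-4,6-dimethoxybenzaldehyde (4,6-dimethoxysalicylaldehyde) | COc1cc(O)c(C=O)c(OC)c1 | starting material
5 | 2-(benzyloxy)-4,6-dimethoxybenzaldehyde | COc1cc(OCc2ccccc2)c(C=O)c(OC)c1 | intermediate
6 | 2-(benzyloxy)-4,6-dimethoxyphenyl formate | COc1cc(OCc2ccccc2)c(OC=O)c(OC)c1 | intermediate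
7 | 2-(benzyloxy)-4,6-dimethoxyphenol | COc1cc(OCc2ccccc2)c(O)c(OC)c1 | intermediate
8 | 1-iodo-3,5-dimethoxybenzene | COc1cc(I)cc(OC)c1 | starting material
9 | 1-(benzyloxy)-2-(3,5-dimethoxyphenoxy)-3,5-dimethoxybenzene | COc1cc(OC)cc(Oc2c(OC)cc(OC)cc2OCc2ccccc2)c1 | intermediate
10 | 2-(3,5-dimethoxyphenoxy)-3,5-dimethoxyphenol (AB phenol) | COc1cc(OC)cc(Oc2c(OC)cc(OC)cc2O)c1 | intermediate
11 | 2,4,6-trimethoxyphenol | COc1cc(OC)c(O)c(OC)c1 | starting material
12 | 2-bromo-4,6-dimethoxybenzaldehyde | COc1cc(Br)c(C=O)c(OC)c1 | starting material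
13 | 2,4-dimethoxy-6-(2,4,6-trimethoxyphenoxy)benzaldehyde | COc1cc(Oc2c(OC)cc(OC)cc2OC)c(C=O)c(OC)c1 | intermediate
14 | 2,4-dimethoxy-6-(2,4,6-trimethoxyphenoxy)phenyl formate | COc1cc(Oc2c(OC)cc(OC)cc2OC)c(OC=O)c(OC)c1 | intermediate
15 | 2,4-dimethoxy-6-(2,4,6-trimethoxyphenoxy)phenol (DE phenol) | COc1cc(Oc2c(OC)cc(OC)cc2OC)c(O)c(OC)c1 | intermediate
16 | 4-bromo-6-{[2-(3,5-dimethoxyphenoxy)-3,5-dimethoxyphenoxy]methyl}-2H-pyran-2-one | O=c1cc(Br)cc(COc2cc(OC)cc(OC)c2Oc2cc(OC)cc(OC)c2)o1 | intermediate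
17 | 4-[2,4-dimethoxy-6-(2,4,6-trimethoxyphenoxy)phenoxy]-6-{[2-(3,5-dimethoxyphenoxy)-3,5-dimethoxyphenoxy]methyl}-2H-pyran-2-one | O=c1cc(Oc2c(OC)cc(OC)cc2Oc2c(OC)cc(OC)cc2OC)cc(COc2cc(OC)cc(OC)c2Oc2cc(OC)cc(OC)c2)o1 | intermediate
18 | methyl (2E)-3-[2,4-dimethoxy-6-(2,4,6-trimethoxyphenoxy)phenoxy]-6-[2-(3,5-dimethoxyphenoxy)-3,5-dimethoxyphenoxy]-5-oxohex-2-enoate (ester and ketone arm cis) | COC(=O)/C=C(\CC(=O)COc1cc(OC)cc(OC)c1Oc1cc(OC)cc(OC)c1)Oc1c(OC)cc(OC)cc1Oc1c(OC)cc(OC)cc1OC | intermediate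
19 | 2-[2-(3,5-dimethoxyphenoxy)-3,5-dimethoxyphenoxy]-5-[2,4-dimethoxy-6-(2,4,6-trimethoxyphenoxy)phenoxy]benzene-1,3-diol | COc1cc(OC)cc(Oc2c(OC)cc(OC)cc2Oc2c(O)cc(Oc3c(OC)cc(OC)cc3Oc3c(OC)cc(OC)cc3OC)cc2O)c1 | intermediate
20 | 2-[2-(3,5-dihydroxyphenoxy)-3,5-dihydroxyphenoxy]-5-[2,4-dihydroxy-6-(2,4,6-trihydroxyphenoxy)phenoxy]benzene-1,3-diol (CNP0018313.0) | Oc1cc(O)cc(Oc2c(O)cc(O)cc2Oc2c(O)cc(Oc3c(O)cc(O)cc3Oc3c(O)cc(O)cc3O)cc2O)c1 | target

Total step count: 12.
Longest linear sequence: 8 steps (steps 3, 4, 5, 6, 9, 10, 11, 12).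

Steps most likely to fail

1. Step 11. Methoxide may exchange the ring D aryloxide at C4, on the pyrone or on the opened enol ether, faster than the chain closes, or the opened dienolate may not reach the terminal enolate needed for closure. The fallback sets out from 15 and comes back to the route at 20. It brings ring C in as a ready-made benzaldehyde and grows the chain one ring at a time by Ullmann etherification and Baeyer–Villiger oxidation. 15 is coupled with 4-bromo-2,6-dimethoxybenzaldehyde (CuI, picolinic acid, K3PO4, DMSO, 90 °C) to give 4-[2,4-dimethoxy-6-(2,4,6-trimethoxyphenoxy)phenoxy]-2,6-dimethoxybenzaldehyde F1. mCPBA converts F1 into 4-[2,4-dimethoxy-6-(2,4,6-trimethoxyphenoxy)phenoxy]-2,6-dimethoxyphenyl formate F2, and methanolysis gives 4-[2,4-dimethoxy-6-(2,4,6-trimethoxyphenoxy)phenoxy]-2,6-dimethoxyphenol F3. F3 is coupled with 12 under the same copper conditions to give 2-{4-[2,4-dimethoxy-6-(2,4,6-trimethoxyphenoxy)phenoxy]-2,6-dimethoxyphenoxy}-4,6-dimethoxybenzaldehyde F4. This is oxidised through 2-{4-[2,4-dimethoxy-6-(2,4,6-trimethoxyphenoxy)phenoxy]-2,6-dimethoxyphenoxy}-4,6-dimethoxyphenyl formate F5 to 2-{4-[2,4-dimethoxy-6-(2,4,6-trimethoxyphenoxy)phenoxy]-2,6-dimethoxyphenoxy}-4,6-dimethoxyphenol F6. Ullmann coupling of F6 with 8 gives the undeca-O-methyl pentamer F7, and BBr3 under the conditions of step 12 should cleave all eleven methyl ethers to 20.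

2. Step 9. The phenoxide may not discriminate between the CH2Br carbon and C4, giving the C4 ether or the doubly substituted pyrone. The fallback sets out from 10 and comes back to the route at 16. It attaches the ether oxygen before the pyrone exists. 10 is alkylated with methyl bromoacetate (K2CO3, acetone) to give methyl [2-(3,5-dimethoxyphenoxy)-3,5-dimethoxyphenoxy]acetate F8. The dianion of methyl acetoacetate (NaH, then n-BuLi, THF, 0 °C) is acylated by F8 in a Claisen condensation to give methyl 6-[2-(3,5-dimethoxyphenoxy)-3,5-dimethoxyphenoxy]-3,5-dioxohexanoate F9. DBU in refluxing toluene lactonises F9 to 4-hydroxy-6-{[2-(3,5-dimethoxyphenoxy)-3,5-dimethoxyphenoxy]methyl}-2H-pyran-2-one F10. Bu4NBr and P2O5 in toluene, as in step 1, convert F10 into 16.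

3. Step 12. Cleavage of nine ethers may stop short, and the free polyphenol may oxidise during work-up and chromatography. The fallback sets out from 19 and comes back to the route at 20. The crude product of the BBr3 reaction is not isolated as the free phenol but acetylated at once (Ac2O, pyridine, DMAP cat.) to the undeca-O-acetate F11. This should be stable to air and silica, so partly methylated material can be separated and returned to BBr3. Zemplén deacetylation (NaOMe cat., degassed MeOH, argon, then acidic ion-exchange resin) should release 20.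

Further compounds
F1 | step 11 | 4-[2,4-dimethoxy-6-(2,4,6-trimethoxyphenoxy)phenoxy]-2,6-dimethoxybenzaldehyde | O=Cc1c(OC)cc(Oc2c(OC)cc(OC)cc2Oc2c(OC)cc(OC)cc2OC)cc1OC
F2 | step 11 | 4-[2,4-dimethoxy-6-(2,4,6-trimethoxyphenoxy)phenoxy]-2,6-dimethoxyphenyl formate | O=COc1c(OC)cc(Oc2c(OC)cc(OC)cc2Oc2c(OC)cc(OC)cc2OC)cc1OC
F3 | step 11 | 4-[2,4-dimethoxy-6-(2,4,6-trimethoxyphenoxy)phenoxy]-2,6-dimethoxyphenol | Oc1c(OC)cc(Oc2c(OC)cc(OC)cc2Oc2c(OC)cc(OC)cc2OC)cc1OC
F4 | step 11 | 2-{4-[2,4-dimethoxy-6-(2,4,6-trimethoxyphenoxy)phenoxy]-2,6-dimethoxyphenoxy}-4,6-dimethoxybenzaldehyde | O=Cc1c(OC)cc(OC)cc1Oc1c(OC)cc(Oc2c(OC)cc(OC)cc2Oc2c(OC)cc(OC)cc2OC)cc1OC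
F5 | step 11 | 2-{4-[2,4-dimethoxy-6-(2,4,6-trimethoxyphenoxy)phenoxy]-2,6-dimethoxyphenoxy}-4,6-dimethoxyphenyl formate | O=COc1c(OC)cc(OC)cc1Oc1c(OC)cc(Oc2c(OC)cc(OC)cc2Oc2c(OC)cc(OC)cc2OC)cc1OC
F6 | step 11 | 2-{4-[2,4-dimethoxy-6-(2,4,6-trimethoxyphenoxy)phenoxy]-2,6-dimethoxyphenoxy}-4,6-dimethoxyphenol | Oc1c(OC)cc(OC)cc1Oc1c(OC)cc(Oc2c(OC)cc(OC)cc2Oc2c(OC)cc(OC)cc2OC)cc1OC
F7 | step 11 | undeca-O-methyl pentamer, 1-[2-(3,5-dimethoxyphenoxy)-3,5-dimethoxyphenoxy]-4-[2,4-dimethoxy-6-(2,4,6-trimethoxyphenoxy)phenoxy]-2,6-dimethoxybenzene | COc1cc(OC)cc(Oc2c(OC)cc(OC)cc2Oc2c(OC)cc(Oc3c(OC)cc(OC)cc3Oc3c(OC)cc(OC)cc3OC)cc2OC)c1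
F8 | step 9 | methyl [2-(3,5-dimethoxyphenoxy)-3,5-dimethoxyphenoxy]acetate | COC(=O)COc1cc(OC)cc(OC)c1Oc1cc(OC)cc(OC)c1
F9 | step 9 | methyl 6-[2-(3,5-dimethoxyphenoxy)-3,5-dimethoxyphenoxy]-3,5-dioxohexanoate | COC(=O)CC(=O)CC(=O)COc1cc(OC)cc(OC)c1Oc1cc(OC)cc(OC)c1
F10 | step 9 | 4-hydroxy-6-{[2-(3,5-dimethoxyphenoxy)-3,5-dimethoxyphenoxy]methyl}-2H-pyran-2-one | O=c1cc(O)cc(COc2cc(OC)cc(OC)c2Oc2cc(OC)cc(OC)c2)o1
F11 | step 12 | undeca-O-acetate of 20 | CC(=O)Oc1cc(OC(C)=O)cc(Oc2c(OC(C)=O)cc(OC(C)=O)cc2Oc2c(OC(C)=O)cc(Oc3c(OC(C)=O)cc(OC(C)=O)cc3Oc3c(OC(C)=O)cc(OC(C)=O)cc3OC(C)=O)cc2OC(C)=O)c1
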